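**Strategy.** The route rests on cutting the O1–C2 bond of ring C. Ring C, a 3-hydroxy-4-pyranone, is treated as the ring-enlarged form of an aurone. The benzofuranone already holds C4=O, the carbon that becomes C3 with its oxygen, and the ether oxygen O1, which has to shift from that carbon to the neighbouring benzylic one (C2). Alkali on the acetylated aurone dibromide should strip the esters, open the five-membered ring to a phenoxide 1,2-diketone and reclose it through O1 on the benzylic bromide, giving the flavonol with its C5' bromine intact. That bromide then takes the ring B prenyl group by Stille coupling. A 7-O-prenyl ether delivers the C8 1,1-dimethylallyl group by Claisen rearrangement.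

Key step: step 4

Remark on the chemistry: the aurone dibromide and the transient species of the ring expansion are racemic (one enantiomer is drawn), and the target has no stereocentre. Tributyl(3-methylbut-2-en-1-yl)stannane is taken as a purchased reagent.

**Step 1**
Reactants: 1 4,6-dihydroxybenzofuran-3(2H)-one; 2 3-bromo-4,5-dihydroxybenzaldehyde
Product: 3 (Z)-2-(3-bromo-4,5-dihydroxybenzylidene)-4,6-dihydroxybenzofuran-3(2H)-one
Conditions: conc. HCl (cat.), AcOH, 60 °C
Reagents that add atoms: none
Why: Acid-catalysed aldol condensation of the C2 methylene of 1 with the aldehyde and dehydration (Knoevenagel type) should give the aurone, the reversible elimination settling on the more stable (Z)-alkene with the aryl group on the side of O1.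

**Step 2**
Reactants: 3 (Z)-aurone
Product: 4 (Z)-aurone tetraacetate (4,6-diacetoxy ring A, 4,5-diacetoxy-3-bromophenyl ring B)
Conditions: Ac2O, pyridine, DMAP (cat.), rt
Reagents that add atoms: acetic anhydride, CC(=O)OC(C)=O
Why: Pyridine/DMAP-promoted O-acylation of all four phenols, the hydrogen-bonded 4-OH included, makes both rings poor substrates for electrophilic bromination in step 3.

**Step 3**
Reactants: 4 (Z)-aurone tetraacetate
Product: 5 racemic (2R*,αS*)-2-bromo-2-[bromo(3-bromo-4,5-diacetoxyphenyl)methyl]-3-oxo-2,3-dihydrobenzofuran-4,6-diyl diacetate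
Conditions: Br2 (1.05 equiv), CHCl3, 0 °C → rt, dark
Reagents that add atoms: bromine, BrBr
Why: Electrophilic addition of bromine to the exocyclic enol-ether alkene should outpace substitution on the acetoxy-deactivated rings; anti addition to the (Z)-alkene sets the (2R*,αS*) relative configuration, and a second diastereomer would serve equally because both centres vanish in step 4.

**Step 4**
Reactants: 5 aurone dibromide tetraacetate
Product: 9 5'-bromoquercetin, via tetrahydroxy dibromide 6 (not isolated), via bromo diketone 7 (not isolated), via flavan-3,4-dione 8 (not isolated)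
Conditions: KOH (10 equiv), EtOH/H2O 4:1, degassed, argon, 0 °C → 50 °C; then 2 M HCl
Reagents that add atoms: potassium hydroxide, [K+].[OH-]
Why: Hydroxide should first cleave the four aryl acetates (6) and then exchange the bromide at C2, a carbon flanked by the ring oxygen and the ketone, so that the ring opens there to the phenoxide of bromo diketone 7. That phenoxide oxygen, the future O1 (the 2,4,6-trioxygenated ring is symmetric, so either ortho oxygen gives the same product), attacks the benzylic CHBr carbon with loss of bromide in a 6-exo-tet closure, which makes the O1–C2 bond and ring C as flavan-3,4-dione 8; keto–enol tautomerisation then gives the 3-hydroxy-4-pyranone 9. The closest known reaction is the Auwers flavonol synthesis, the ring expansion of aurone dibromides in alcoholic alkali. No stereocentre is kept: the two centres of 5 and the transient C2 centre of 8 all end as sp2 carbons. The selectivity required is closure to the six-membered ring and not back to a five-membered one, together with survival of the aryl C5'–Br bond: after C2 has turned into a ketone it carries nothing that can leave, so the phenoxide can only alkylate the benzylic carbon, the gain in aromaticity on tautomerisation of 8 pulls the sequence forward, and an aryl bromide does not react with hydroxide under these conditions. Air is excluded because the polyphenoxide of 9 is easily oxidised.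

**Step 5**
Reactants: 9 5'-bromoquercetin
Product: 10 5'-bromoquercetin 3,5,7,3',4'-pentaacetate
Conditions: Ac2O, pyridine, DMAP (cat.), 60 °C
Reagents that add atoms: acetic anhydride, CC(=O)OC(C)=O
Why: Exhaustive O-acetylation (pyridine/DMAP acyl transfer), pushed to include the chelated 5-OH by warming, masks all five hydroxyls so that the coupling, etherification and thermal steps meet no free phenol.

**Step 6**
Reactants: 10 5'-bromoquercetin pentaacetate; 11 tributyl(3-methylbut-2-en-1-yl)stannane
Product: 12 5'-(3-methylbut-2-en-1-yl)quercetin pentaacetate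
Conditions: Pd(PPh3)4 (5 mol%), toluene, 105 °C, argon
Reagents that add atoms: none
Why: Migita–Kosugi–Stille coupling: zerovalent palladium inserts into the only aryl–halogen bond (C5'–Br), the allyl-type stannane transmetalates, and reductive elimination at the less substituted allyl terminus should give the linear prenyl arene under neutral conditions that leave the acetates alone.

**Step 7**
Reactants: 12 5'-prenylquercetin pentaacetate; 13 prenyl bromide (1-bromo-3-methylbut-2-ene)
Product: 15 7-O-prenyl-5'-prenylquercetin 3,5,3',4'-tetraacetate, via 7-hydroxy tetraacetate 14 (not isolated)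
Conditions: K2CO3 (anhydrous, 1.5 equiv), 13 (1.2 equiv), acetone, reflux
Reagents that add atoms: none
Why: Selective deacylative etherification of a flavonol polyacetate: the 7-ester is the most labile because its phenoxide is conjugated with the C4 carbonyl through ring A, so carbonate cleaves it first and phenoxide 14 is trapped by Williamson O-alkylation (SN2 at the primary allylic carbon), while the other four esters should stay.

**Step 8**
Reactants: 15 7-O-prenyl tetraacetate
Product: 17 8-(2-methylbut-3-en-2-yl)-5'-prenylquercetin 3,5,7,3',4'-pentaacetate, via 8-(1,1-dimethylallyl)-7-hydroxy tetraacetate 16 (not isolated)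
Conditions: Ac2O (5 equiv), PhNEt2, 190 °C, sealed tube, argon
Reagents that add atoms: acetic anhydride, CC(=O)OC(C)=O
Why: Aromatic Claisen rearrangement: the [3,3]-sigmatropic shift moves the allyl unit from O7 to an ortho carbon with allylic inversion and so forms the C8–C(CH3)2CH=CH2 bond; C8 is expected over C6 because the C7–C8 bond of a benzopyranone has the higher double-bond character (as in 7-allyloxychromones and -coumarins) and C6 is crowded by the 5-acetate, and acetylation of phenol 16 in the flask should block abnormal Claisen isomerisation and ring closure onto the new alkene.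

**Step 9**
Reactants: 17 pentaacetate of the target
Product: 18 target CNP0196880.0, 2-[3,4-dihydroxy-5-(3-methylbut-2-en-1-yl)phenyl]-3,5,7-trihydroxy-8-(2-methylbut-3-en-2-yl)-4H-chromen-4-one
Conditions: K2CO3 (0.3 equiv), MeOH/THF 3:1, degassed, argon, 0 °C → rt; then aq. NH4Cl
Reagents that add atoms: none
Why: Base-catalysed transesterification of the aryl acetates by methanol (Zemplén-type methanolysis) should free all five hydroxyls without acid, which would cyclise the prenyl and 1,1-dimethylallyl groups onto their ortho hydroxyls, and without oxygen, which would degrade the catechol flavonol.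

**Compound list**

1 | 4,6-dihydroxybenzofuran-3(2H)-one | O=C1COc2cc(O)cc(O)c12 | starting material
2 | 3-bromo-4,5-dihydroxybenzaldehyde | O=Cc1cc(O)c(O)c(Br)c1 | starting material
3 | (Z)-2-(3-bromo-4,5-dihydroxybenzylidene)-4,6-dihydroxybenzofuran-3(2H)-one | O=C1c2c(O)cc(O)cc2O/C1=C\c1cc(O)c(O)c(Br)c1 | intermediate
4 | (Z)-2-(3-bromo-4,5-diacetoxybenzylidene)-3-oxo-2,3-dihydrobenzofuran-4,6-diyl diacetate | O=C1c2c(OC(C)=O)cc(OC(C)=O)cc2O/C1=C\c1cc(OC(C)=O)c(OC(C)=O)c(Br)c1 | intermediate
5 | racemic (2R*,αS*)-2-bromo-2-[bromo(3-bromo-4,5-diacetoxyphenyl)methyl]-3-oxo-2,3-dihydrobenzofuran-4,6-diyl diacetate, (2R,αS) drawn | O=C1c2c(OC(C)=O)cc(OC(C)=O)cc2O[C@]1(Br)[C@@H](Br)c1cc(OC(C)=O)c(OC(C)=O)c(Br)c1 | intermediate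
6 | racemic (2R*,αS*)-2-bromo-2-[bromo(3-bromo-4,5-dihydroxyphenyl)methyl]-4,6-dihydroxybenzofuran-3(2H)-one, not isolated | O=C1c2c(O)cc(O)cc2O[C@]1(Br)[C@@H](Br)c1cc(O)c(O)c(Br)c1 | intermediate
7 | racemic 3-bromo-3-(3-bromo-4,5-dihydroxyphenyl)-1-(2,4,6-trihydroxyphenyl)propane-1,2-dione, (3S) drawn, not isolated | O=C(c1c(O)cc(O)cc1O)C(=O)[C@@H](Br)c1cc(O)c(O)c(Br)c1 | intermediate
8 | racemic 2-(3-bromo-4,5-dihydroxyphenyl)-5,7-dihydroxychromane-3,4-dione, (2R) drawn, not isolated | O=C1c2c(O)cc(O)cc2O[C@H](c2cc(O)c(O)c(Br)c2)C1=O | intermediate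
9 | 5'-bromoquercetin, 2-(3-bromo-4,5-dihydroxyphenyl)-3,5,7-trihydroxy-4H-chromen-4-one | O=c1c(O)c(-c2cc(O)c(O)c(Br)c2)oc2cc(O)cc(O)c12 | intermediate
10 | 5'-bromoquercetin 3,5,7,3',4'-pentaacetate | O=c1c(OC(C)=O)c(-c2cc(OC(C)=O)c(OC(C)=O)c(Br)c2)oc2cc(OC(C)=O)cc(OC(C)=O)c12 | intermediate
11 | tributyl(3-methylbut-2-en-1-yl)stannane | CCCC[Sn](CCCC)(CCCC)CC=C(C)C | starting material
12 | 5'-(3-methylbut-2-en-1-yl)quercetin 3,5,7,3',4'-pentaacetate | O=c1c(OC(C)=O)c(-c2cc(OC(C)=O)c(OC(C)=O)c(CC=C(C)C)c2)oc2cc(OC(C)=O)cc(OC(C)=O)c12 | intermediate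
13 | prenyl bromide, 1-bromo-3-methylbut-2-ene | CC(C)=CCBr | starting material
14 | 5'-prenylquercetin 3,5,3',4'-tetraacetate with free 7-OH, not isolated | O=c1c(OC(C)=O)c(-c2cc(OC(C)=O)c(OC(C)=O)c(CC=C(C)C)c2)oc2cc(O)cc(OC(C)=O)c12 | intermediate
15 | 7-O-(3-methylbut-2-en-1-yl)-5'-prenylquercetin 3,5,3',4'-tetraacetate | O=c1c(OC(C)=O)c(-c2cc(OC(C)=O)c(OC(C)=O)c(CC=C(C)C)c2)oc2cc(OCC=C(C)C)cc(OC(C)=O)c12 | intermediate
16 | 8-(2-methylbut-3-en-2-yl)-5'-prenylquercetin 3,5,3',4'-tetraacetate with free 7-OH, not isolated | O=c1c(OC(C)=O)c(-c2cc(OC(C)=O)c(OC(C)=O)c(CC=C(C)C)c2)oc2c(C(C)(C)C=C)c(O)cc(OC(C)=O)c12 | intermediate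
17 | 8-(2-methylbut-3-en-2-yl)-5'-prenylquercetin 3,5,7,3',4'-pentaacetate | O=c1c(OC(C)=O)c(-c2cc(OC(C)=O)c(OC(C)=O)c(CC=C(C)C)c2)oc2c(C(C)(C)C=C)c(OC(C)=O)cc(OC(C)=O)c12 | intermediate
18 | CNP0196880.0, 2-[3,4-dihydroxy-5-(3-methylbut-2-en-1-yl)phenyl]-3,5,7-trihydroxy-8-(2-methylbut-3-en-2-yl)-4H-chromen-4-one | C=CC(C)(C)c1c(O)cc(O)c2c(=O)c(O)c(-c3cc(O)c(O)c(CC=C(C)C)c3)oc12 | target

**Total step count:** 9
**Longest linear sequence:** 9 steps (1 or 2 → 18)

**Steps most likely to fail**

1. Step 4 (ring expansion). Base may strip HBr across C2–Cα to an α-bromoaurone, which hydrolyses to a 2-aroylbenzofuranone, instead of substituting at C2. The electron-rich 1,2-diketone may also be cleaved or air-oxidised as its polyphenoxide. Fallback, setting out from 2 and rejoining at 9, builds the flavonol by hydroxylating a flavone. Methylation of 2 (MeI, K2CO3, DMF) should give 3-bromo-4,5-dimethoxybenzaldehyde F1. Claisen–Schmidt condensation with purchased 2'-hydroxy-4',6'-dimethoxyacetophenone (KOH, EtOH) should give (E)-3-(3-bromo-4,5-dimethoxyphenyl)-1-(2-hydroxy-4,6-dimethoxyphenyl)prop-2-en-1-one F2. Oxidative cyclisation (I2 cat., DMSO, 130 °C) should give 2-(3-bromo-4,5-dimethoxyphenyl)-5,7-dimethoxy-4H-chromen-4-one F3. Epoxidation of the C2–C3 bond with dimethyldioxirane and acid-induced opening (p-TsOH) should give 2-(3-bromo-4,5-dimethoxyphenyl)-3-hydroxy-5,7-dimethoxy-4H-chromen-4-one F4. BBr3 (CH2Cl2, −78 °C → rt) then removes the four methyl ethers to give 9.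

2. Step 8 (Claisen rearrangement). The allyl unit may migrate to C6 instead of C8, or the ether may fragment thermally with loss of the prenyl group before the shift. Fallback, setting out from 10 and rejoining at 17, makes both side chains by cross-coupling on an iodide/bromide pair. Thiophenol/imidazole in NMP at 0 °C should remove only the 7-acetate to give 5'-bromoquercetin 3,5,3',4'-tetraacetate F5. N-Iodosuccinimide (1 equiv, MeCN, 0 °C) should iodinate ortho to the free 7-OH at C8, the more reactive position of a 7-hydroxybenzopyranone, to give 5'-bromo-8-iodoquercetin 3,5,3',4'-tetraacetate F6. Ac2O/pyridine then gives 5'-bromo-8-iodoquercetin pentaacetate F7. Suzuki–Miyaura coupling of the C8 iodide, which reacts before the C5' bromide, with 3-methylbut-2-enylboronic acid pinacol ester should give 5'-bromo-8-(2-methylbut-3-en-2-yl)quercetin pentaacetate F8. This coupling uses Pd(OAc)2 with a bulky biarylphosphine chosen for bond formation at the substituted (γ) allyl terminus, and anhydrous K3PO4 in THF. The Stille coupling of step 6 with 11 then gives 17.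

3. Step 6 (Stille prenylation). Allylic transposition at palladium may give the branched 1,1-dimethylallyl arene, and slow transmetalation next to the ortho acetate may lead to protodebromination. Fallback, setting out from 10 and rejoining at 12, uses an allyl group whose transposition is degenerate. Stille coupling with allyltributylstannane (Pd(PPh3)4, toluene, 105 °C) should give 5'-allylquercetin pentaacetate F9. Olefin cross-metathesis with 2-methylbut-2-ene (second-generation Grubbs catalyst, CH2Cl2, 40 °C) then gives 12.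

**Further compounds**

F1 | step 4 | 3-bromo-4,5-dimethoxybenzaldehyde | COc1cc(C=O)cc(Br)c1OC
F2 | step 4 | (E)-3-(3-bromo-4,5-dimethoxyphenyl)-1-(2-hydroxy-4,6-dimethoxyphenyl)prop-2-en-1-one | COc1cc(O)c(C(=O)/C=C/c2cc(OC)c(OC)c(Br)c2)c(OC)c1
F3 | step 4 | 2-(3-bromo-4,5-dimethoxyphenyl)-5,7-dimethoxy-4H-chromen-4-one | COc1cc(OC)c2c(=O)cc(-c3cc(OC)c(OC)c(Br)c3)oc2c1
F4 | step 4 | 2-(3-bromo-4,5-dimethoxyphenyl)-3-hydroxy-5,7-dimethoxy-4H-chromen-4-one | COc1cc(OC)c2c(=O)c(O)c(-c3cc(OC)c(OC)c(Br)c3)oc2c1
F5 | step 8 | 5'-bromoquercetin 3,5,3',4'-tetraacetate with free 7-OH | O=c1c(OC(C)=O)c(-c2cc(OC(C)=O)c(OC(C)=O)c(Br)c2)oc2cc(O)cc(OC(C)=O)c12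
F6 | step 8 | 5'-bromo-8-iodoquercetin 3,5,3',4'-tetraacetate with free 7-OH | O=c1c(OC(C)=O)c(-c2cc(OC(C)=O)c(OC(C)=O)c(Br)c2)oc2c(I)c(O)cc(OC(C)=O)c12
F7 | step 8 | 5'-bromo-8-iodoquercetin 3,5,7,3',4'-pentaacetate | O=c1c(OC(C)=O)c(-c2cc(OC(C)=O)c(OC(C)=O)c(Br)c2)oc2c(I)c(OC(C)=O)cc(OC(C)=O)c12
F8 | step 8 | 5'-bromo-8-(2-methylbut-3-en-2-yl)quercetin 3,5,7,3',4'-pentaacetate | O=c1c(OC(C)=O)c(-c2cc(OC(C)=O)c(OC(C)=O)c(Br)c2)oc2c(C(C)(C)C=C)c(OC(C)=O)cc(OC(C)=O)c12
F9 | step 6 | 5'-allylquercetin 3,5,7,3',4'-pentaacetate | O=c1c(OC(C)=O)c(-c2cc(OC(C)=O)c(OC(C)=O)c(CC=C)c2)oc2cc(OC(C)=O)cc(OC(C)=O)c12
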